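Larch still holds 21.2 % of its starting material at 20.0 min, more than oak's 0 %, and oak has twice the reagent, so I watch the reagent as the likely limiting reagent.

| setting | elm | larch | oak | flask |
|---|---|---|---|---|
| starting material | 0.20 M | 0.20 M | 0.20 M | 0.20 M |
| second substrate | 0.40 M | 0.40 M | 0.40 M | 0.400 M |
| reagent | 0.20 M | 0.20 M | 0.40 M | 0.200 M |
| precatalyst | 0.87 mM | 2 mM | 1.3 mM | 1.3 mM |
| remark | run made earlier | run made earlier | run made earlier |  |
| time |  |  |  | 15 min |

| run | time / min | target / % | starting material / % |
|---|---|---|---|
| elm | 1.33 | 3.8 | 97.4 |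
| elm | 2.50 | 9.8 | 90.2 |
| elm | 5.00 | 26.7 | 74.0 |
| elm | 10.0 | 52.7 | 47.0 |
| elm | 20.0 | 74.9 | 26.1 |
| larch | 1.50 | 7.5 | 93.9 |
| larch | 5.00 | 42.6 | 57.1 |
| larch | 8.00 | 60.6 | 37.0 |
| larch | 12.0 | 74.9 | 23.9 |
| larch | 20.0 | 80.0 | 21.2 |
| oak | 1.33 | 8.3 | 93.7 |
| oak | 2.50 | 18.7 | 81.8 |
| oak | 5.00 | 47.1 | 49.4 |
| oak | 10.0 | 89.0 | 12.8 |
| oak | 20.0 | 99.9 | 0 |

(standard deviation of a reading: 1 percentage point)

1. target present at 15 min, in percent of the starting material charged
2. starting material present at 15 min, in percent of the starting material charged

Elm at 20.0 min and larch at 12.0 min read the same target, 74.9 %, so as read, precatalyst speeds the clock with exponent 0.614. I fold time and precatalyst into θ = (t/20.0 min)·(c(precatalyst)/0.87 mM)^n, the stretched time, which is the fraction of elm's last reading time a flask has run on elm's clock; for this flask it is 0.960. That is 19.2 min on elm, and a straight line between elm's last readings gives my 73.1 % target, with about 26.9 % starting material.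

Is one number enough? Larch at 8.00 min reads 60.6 %, and θ predicts 60.1 %. Oak at 10.0 min reads 89.0 % against a predicted 58.9 %, so θ does not carry over to oak, with its 0.40 M of reagent; this flask has elm's 0.200 M.

The forecast says 74 % and 26 %, holding that “some reagent is probably wasted”.

This flask gives 73.9 % target and 25.6 % starting material.

    starting material + free catalyst ⇌ catalyst intermediate A (K = 140 /M, k = 9.10 /M/s)
    reagent + catalyst intermediate A → free catalyst + target (k = 6.50 /M/s)
    second substrate + free catalyst ⇌ catalyst intermediate B (K = 2.00 /M, k = 3.20 /M/s)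
    reagent + catalyst intermediate B → free catalyst + second product (k = 4.70 /M/s)
    precatalyst → free catalyst (k = 0.00410 /s)
    2 catalyst intermediate A ⇌ resting dimer, settled at all times (K = 850 /M)

A neighbour read at 6.0 min has θ = 0.384, and elm's curve there gives 40.6 %; it holds 40.2 % target. By 15.0 min this flask has 6.8 % of its reagent left. Catalyst intermediate B matters in two ways here: without its falling back to second substrate and free catalyst, this flask's target stands at 48.7 % rather than 73.9 %. Part of the shortfall is reagent spent on catalyst intermediate B: without that step, this flask's target stands at 83.9 %, which is 38 % of what is missing.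

Readings and results are simulated from invented constants; noise was put on by code.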